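**Plan**

1. Core numbering used throughout: 3,7-dioxabicyclo[3.3.0]octan-2-one with C1/C5 at the fusion, C2 the carbonyl, O3, C4 (3,4,5-trihydroxyphenyl), C6H2, O7 and C8 (3,4-dihydroxyphenyl). Ring A is the lactone and ring B the tetrahydrofuran. The target is (1S,4S,5R,8S), cis-fused, with both aryl groups exo.
2. Enabling feature: C2 touches the skeleton only at C1 and O3. O3–C4–C5–C1 has the spacing of a homoallylic alcohol once ring B carries a C1=C8 enol ether, so ring A can be closed around one molecule of CO that the C4 hydroxyl steers to C1.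
3. Cuts, in retrosynthetic order: the five O–benzyl bonds; C1–C2, C2–O3 and C8–H (hydroformylation and lactol closure); O7–C8 (5-endo hydroalkoxylation); C8–aryl (Sonogashira coupling); C4–C5 (allenylzinc addition to an aldehyde).
4. Forward: the open chain C4–C5(C6)–C1≡C8 is joined first, ring B closes as a 2,3-dihydrofuran, and ring A closes last as a lactol. Oxidation and debenzylation follow.
5. Stereochemistry: one asymmetric transfer hydrogenation sets a propargylic carbinol. Its configuration passes through an axially chiral allenylzinc to C5 and, by a cyclic anti transition state, to C4. C1 and C8 come from tethered syn addition on the ring face that carries the C5 side chain.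

Key step: step 11

Remark: the lactol of the key step is expected as an anomeric mixture. The exo-hydroxy anomer is drawn, and both anomers give the same lactone on oxidation.

**Step 1**
Reactants: 1 (tert-butyldimethylsilyloxy)acetaldehyde; 2 trimethylsilylacetylene
Product: 4 rac-1-(tert-butyldimethylsilyloxy)-4-(trimethylsilyl)but-3-yn-2-ol, via lithium (trimethylsilyl)acetylide 3 (not isolated)
Conditions: 2, n-BuLi, THF, −78 °C; then 1, −78 °C
Reagents that add atoms: none
Why: 1,2-addition of a lithium acetylide to an aldehyde is fast at low temperature and spares the silyl ether; the racemic carbinol is erased in step 2.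

**Step 2**
Reactants: 4 rac-1-(tert-butyldimethylsilyloxy)-4-(trimethylsilyl)but-3-yn-2-ol
Product: 5 1-(tert-butyldimethylsilyloxy)-4-(trimethylsilyl)but-3-yn-2-one
Conditions: Dess–Martin periodinane, CH2Cl2, 0 °C to rt
Reagents that add atoms: none
Why: Dess–Martin oxidation converts propargylic alcohols into ynones under nearly neutral conditions that leave the O-silyl and C-silyl groups in place.

**Step 3**
Reactants: 5 1-(tert-butyldimethylsilyloxy)-4-(trimethylsilyl)but-3-yn-2-one
Product: 6 (S)-1-(tert-butyldimethylsilyloxy)-4-(trimethylsilyl)but-3-yn-2-ol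
Conditions: Ru[(R,R)-TsDPEN](p-cymene) (16-electron amido complex, 1 mol %), i-PrOH, rt
Reagents that add atoms: none
Why: in the Noyori asymmetric transfer hydrogenation of alkynyl ketones the alkynyl group takes the place of the aryl group of an aryl ketone, so the (R,R) catalyst should give the carbinol drawn (labelled S only because CH2OSi outranks the alkynyl carbon) without reducing the triple bond.

**Step 4**
Reactants: 6 (S)-1-(tert-butyldimethylsilyloxy)-4-(trimethylsilyl)but-3-yn-2-ol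
Product: 7 (S)-1-(tert-butyldimethylsilyloxy)-4-(trimethylsilyl)but-3-yn-2-yl methanesulfonate
Conditions: MsCl, Et3N, CH2Cl2, −78 to 0 °C
Reagents that add atoms: methanesulfonyl chloride CS(=O)(=O)Cl
Why: O-sulfonylation breaks no bond at the stereocentre, so the configuration is retained, and the mesylate is used without storage.

**Step 5**
Reactants: 7 (S)-1-(tert-butyldimethylsilyloxy)-4-(trimethylsilyl)but-3-yn-2-yl methanesulfonate; 8 3,4,5-tris(benzyloxy)benzaldehyde
Product: 10 (1S,2R)-2-[(tert-butyldimethylsilyloxy)methyl]-1-[3,4,5-tris(benzyloxy)phenyl]-4-(trimethylsilyl)but-3-yn-1-ol, via (aS)-allenyl(ethyl)zinc 9 (not isolated)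
Conditions: Pd(OAc)2 (5 mol %), PPh3 (5 mol %), Et2Zn (3 equiv), THF, −78 to −20 °C
Reagents that add atoms: none
Why: in this Marshall–Tamaru propargylation zerovalent palladium displaces the mesylate in an anti SN2′ sense, Et2Zn transmetalates with retention to allenylzinc 9, and 9 adds to 8 through a cyclic SE2′ transition state on its zinc-bearing face; this relays the mesylate configuration to C5 (R), and with the aryl group turned away from the CH2OTBS branch it gives the anti C4 (S) carbinol, the C-silyl group being kept because it raises the anti preference.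

**Step 6**
Reactants: 10 (1S,2R)-2-[(tert-butyldimethylsilyloxy)methyl]-1-[3,4,5-tris(benzyloxy)phenyl]-4-(trimethylsilyl)but-3-yn-1-ol
Product: 11 the C4-O-triisopropylsilyl ether of 10, (1S,2R)-2-[(tert-butyldimethylsilyloxy)methyl]-1-(triisopropylsilyloxy)-1-[3,4,5-tris(benzyloxy)phenyl]-4-(trimethylsilyl)but-3-yne
Conditions: TIPSOTf, 2,6-lutidine, CH2Cl2, 0 °C to rt
Reagents that add atoms: triisopropylsilyl trifluoromethanesulfonate CC(C)[Si](C(C)C)(C(C)C)OS(=O)(=O)C(F)(F)F
Why: silyl triflate/lutidine silylation covers hindered secondary alcohols reliably, and the mask is needed because the C4 hydroxyl is itself homopropargylic and would compete with the C6 hydroxyl in step 9.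

**Step 7**
Reactants: 11 the C4-O-triisopropylsilyl ether of 10
Product: 13 (2R,3S)-2-ethynyl-3-(triisopropylsilyloxy)-3-[3,4,5-tris(benzyloxy)phenyl]propan-1-ol, via terminal alkyne 12 (not isolated)
Conditions: K2CO3 (0.1 equiv), MeOH–THF, rt; then CSA (0.3 equiv), 0 °C
Reagents that add atoms: none
Why: carbonate-catalysed methanolysis removes the alkynyl silane, and the following acid-catalysed methanolysis cleaves the unhindered primary TBS ether far faster than the hindered secondary TIPS ether (selective desilylation by steric differentiation).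

**Step 8**
Reactants: 13 (2R,3S)-2-ethynyl-3-(triisopropylsilyloxy)-3-[3,4,5-tris(benzyloxy)phenyl]propan-1-ol; 14 4-bromo-1,2-bis(benzyloxy)benzene
Product: 15 (2R,3S)-2-{[3,4-bis(benzyloxy)phenyl]ethynyl}-3-(triisopropylsilyloxy)-3-[3,4,5-tris(benzyloxy)phenyl]propan-1-ol
Conditions: Pd(PhCN)2Cl2 (3 mol %), [HP(t-Bu)3]BF4 (6 mol %), CuI (2 mol %), i-Pr2NH, dioxane, rt
Reagents that add atoms: none
Why: Sonogashira coupling with the bulky, electron-rich trialkylphosphine engages electron-rich aryl bromides at room temperature and tolerates a free primary alcohol.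

**Step 9**
Reactants: 15 (2R,3S)-2-{[3,4-bis(benzyloxy)phenyl]ethynyl}-3-(triisopropylsilyloxy)-3-[3,4,5-tris(benzyloxy)phenyl]propan-1-ol
Product: 16 {(S)-[(3R)-5-[3,4-bis(benzyloxy)phenyl]-2,3-dihydrofuran-3-yl][3,4,5-tris(benzyloxy)phenyl]methoxy}triisopropylsilane
Conditions: Ph3PAuNTf2 (2 mol %), 4 Å MS, toluene, rt; then Et3N, filtration through basic alumina
Reagents that add atoms: none
Why: gold-catalysed 5-endo-dig cycloisomerisation of a homopropargylic alcohol closes O7–C8, because the electron-rich aryl group polarises the gold-bound alkyne towards C8 and the 4-exo alternative is strained; dry, finally basic handling protects the enol ether.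

**Step 10**
Reactants: 16 {(S)-[(3R)-5-[3,4-bis(benzyloxy)phenyl]-2,3-dihydrofuran-3-yl][3,4,5-tris(benzyloxy)phenyl]methoxy}triisopropylsilane
Product: 17 (S)-[(3R)-5-[3,4-bis(benzyloxy)phenyl]-2,3-dihydrofuran-3-yl][3,4,5-tris(benzyloxy)phenyl]methanol
Conditions: TBAF, THF, 0 °C to rt
Reagents that add atoms: none
Why: fluoride desilylation runs in a basic medium in which the acid-labile aryl enol ether and the benzyl ethers are inert.

**Step 11**
Reactants: 17 (S)-[(3R)-5-[3,4-bis(benzyloxy)phenyl]-2,3-dihydrofuran-3-yl][3,4,5-tris(benzyloxy)phenyl]methanol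
Product: 20 (1S,2R,4S,5R,8S)-8-[3,4-bis(benzyloxy)phenyl]-4-[3,4,5-tris(benzyloxy)phenyl]-3,7-dioxabicyclo[3.3.0]octan-2-ol, via diphenylphosphinite 18 (not isolated), via hydroxy aldehyde 19 (not isolated)
Conditions: Rh(acac)(CO)2 (5 mol %), Ph2POMe (25 mol %), 4 Å MS, CO/H2 (1:1, 40 bar), THF, 50 °C
Reagents that add atoms: carbon monoxide [C-]#[O+]
Why: Proposed new method: Ph2POMe should exchange its methoxy group for the C4 hydroxyl of 17 (the sieves take up methanol) to give phosphinite 18, whose phosphorus holds the monovalent rhodium hydride against the ring face that carries the C5 side chain; syn hydrometalation then puts hydrogen on C8 and rhodium on C1 within a six-membered Rh–P–O–C4–C5–C1 chelate, and CO insertion, hydrogenolysis of the acyl and ligand exchange release aldehyde 19. The closest known reaction type is the branched-selective hydroformylation of homoallylic alcohols with a catalytic, reversibly bound phosphinite, which ends in γ-lactols, together with the hydroformylation of 2,3-dihydrofuran; a trisubstituted 5-aryl enol ether has not been used in either. The one ring formed, ring A (C1–C2–O3–C4–C5), closes by 5-exo-trig addition of the C4 hydroxyl to the formyl carbon, which is possible only because formyl group and carbinol arm are cis on ring B. C1 is set by the tether (formyl on the face of the C5 arm, hence cis fusion), C8 by the syn course of hydrometalation (its hydrogen cis to C2, so the aryl group ends exo and trans to C2), and the anomeric C2 by equilibration, which does not matter because it is oxidised next. The step needs C1-over-C8 regiochemistry and contra-steric facial selectivity: both rest on the chelate, the first is reinforced because a formyl group at the fully substituted C8 would go against Keulemans' rule, and the C1 rhodium alkyl has no syn β-hydrogen at C5, so the double bond cannot migrate. The medium must stay neutral so that the C4 hydroxyl does not add to the enol ether.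

**Step 12**
Reactants: 20 (1S,2R,4S,5R,8S)-8-[3,4-bis(benzyloxy)phenyl]-4-[3,4,5-tris(benzyloxy)phenyl]-3,7-dioxabicyclo[3.3.0]octan-2-ol
Product: 21 (1S,4S,5R,8S)-8-[3,4-bis(benzyloxy)phenyl]-4-[3,4,5-tris(benzyloxy)phenyl]-3,7-dioxabicyclo[3.3.0]octan-2-one
Conditions: Ag2CO3 on Celite, toluene, reflux
Reagents that add atoms: none
Why: Fétizon oxidation converts lactols into lactones under neutral heterogeneous conditions, both anomers converge, and C1 cannot epimerise because only the cis-fused bicycle is viable.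

**Step 13**
Reactants: 21 (1S,4S,5R,8S)-8-[3,4-bis(benzyloxy)phenyl]-4-[3,4,5-tris(benzyloxy)phenyl]-3,7-dioxabicyclo[3.3.0]octan-2-one
Product: 22 (1S,4S,5R,8S)-8-(3,4-dihydroxyphenyl)-4-(3,4,5-trihydroxyphenyl)-3,7-dioxabicyclo[3.3.0]octan-2-one (CNP0290035.1)
Conditions: H2 (1 atm), 10 % Pd/C, EtOAc–EtOH, rt; work-up under argon
Reagents that add atoms: none
Why: catalytic hydrogenolysis removes the five unhindered primary aryl benzyl ethers much faster than it attacks the two secondary, ring-bound benzylic C–O bonds (C4–O3, C8–O7) in a neutral solvent at 1 atm, so stopping once debenzylation is complete should leave all four stereocentres untouched.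

**Compound list**

1 | (tert-butyldimethylsilyloxy)acetaldehyde | CC(C)(C)[Si](C)(C)OCC=O | starting material
2 | trimethylsilylacetylene | C#C[Si](C)(C)C | starting material
3 | lithium (trimethylsilyl)acetylide | [Li]C#C[Si](C)(C)C | intermediate
4 | rac-1-(tert-butyldimethylsilyloxy)-4-(trimethylsilyl)but-3-yn-2-ol | CC(C)(C)[Si](C)(C)OCC(O)C#C[Si](C)(C)C | intermediate
5 | 1-(tert-butyldimethylsilyloxy)-4-(trimethylsilyl)but-3-yn-2-one | CC(C)(C)[Si](C)(C)OCC(=O)C#C[Si](C)(C)C | intermediate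
6 | (S)-1-(tert-butyldimethylsilyloxy)-4-(trimethylsilyl)but-3-yn-2-ol | CC(C)(C)[Si](C)(C)OC[C@@H](O)C#C[Si](C)(C)C | intermediate
7 | (S)-1-(tert-butyldimethylsilyloxy)-4-(trimethylsilyl)but-3-yn-2-yl methanesulfonate | CC(C)(C)[Si](C)(C)OC[C@@H](OS(C)(=O)=O)C#C[Si](C)(C)C | intermediate
8 | 3,4,5-tris(benzyloxy)benzaldehyde | O=Cc1cc(OCc2ccccc2)c(OCc2ccccc2)c(OCc2ccccc2)c1 | starting material
9 | (aS)-[4-(tert-butyldimethylsilyloxy)-1-(trimethylsilyl)buta-1,2-dien-1-yl](ethyl)zinc | [H]C(CO[Si](C)(C)C(C)(C)C)=[C@@]=C([Zn]CC)[Si](C)(C)C | intermediate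
10 | (1S,2R)-2-[(tert-butyldimethylsilyloxy)methyl]-1-[3,4,5-tris(benzyloxy)phenyl]-4-(trimethylsilyl)but-3-yn-1-ol | O[C@H](c1cc(OCc2ccccc2)c(OCc2ccccc2)c(OCc2ccccc2)c1)[C@@H](CO[Si](C)(C)C(C)(C)C)C#C[Si](C)(C)C | intermediate
11 | C4-O-triisopropylsilyl ether of 10 | CC(C)[Si](C(C)C)(C(C)C)O[C@H](c1cc(OCc2ccccc2)c(OCc2ccccc2)c(OCc2ccccc2)c1)[C@@H](CO[Si](C)(C)C(C)(C)C)C#C[Si](C)(C)C | intermediate
12 | (1S,2R)-2-[(tert-butyldimethylsilyloxy)methyl]-1-(triisopropylsilyloxy)-1-[3,4,5-tris(benzyloxy)phenyl]but-3-yne | CC(C)[Si](C(C)C)(C(C)C)O[C@H](c1cc(OCc2ccccc2)c(OCc2ccccc2)c(OCc2ccccc2)c1)[C@@H](CO[Si](C)(C)C(C)(C)C)C#C | intermediate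
13 | (2R,3S)-2-ethynyl-3-(triisopropylsilyloxy)-3-[3,4,5-tris(benzyloxy)phenyl]propan-1-ol | CC(C)[Si](C(C)C)(C(C)C)O[C@H](c1cc(OCc2ccccc2)c(OCc2ccccc2)c(OCc2ccccc2)c1)[C@@H](CO)C#C | intermediate
14 | 4-bromo-1,2-bis(benzyloxy)benzene | Brc1ccc(OCc2ccccc2)c(OCc2ccccc2)c1 | starting material
15 | (2R,3S)-2-{[3,4-bis(benzyloxy)phenyl]ethynyl}-3-(triisopropylsilyloxy)-3-[3,4,5-tris(benzyloxy)phenyl]propan-1-ol | CC(C)[Si](C(C)C)(C(C)C)O[C@H](c1cc(OCc2ccccc2)c(OCc2ccccc2)c(OCc2ccccc2)c1)[C@@H](CO)C#Cc1ccc(OCc2ccccc2)c(OCc2ccccc2)c1 | intermediate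
16 | {(S)-[(3R)-5-[3,4-bis(benzyloxy)phenyl]-2,3-dihydrofuran-3-yl][3,4,5-tris(benzyloxy)phenyl]methoxy}triisopropylsilane | CC(C)[Si](C(C)C)(C(C)C)O[C@H](c2cc(OCc3ccccc3)c(OCc3ccccc3)c(OCc3ccccc3)c2)[C@H]1COC(c2ccc(OCc3ccccc3)c(OCc3ccccc3)c2)=C1 | intermediate
17 | (S)-[(3R)-5-[3,4-bis(benzyloxy)phenyl]-2,3-dihydrofuran-3-yl][3,4,5-tris(benzyloxy)phenyl]methanol | O[C@H](c2cc(OCc3ccccc3)c(OCc3ccccc3)c(OCc3ccccc3)c2)[C@H]1COC(c2ccc(OCc3ccccc3)c(OCc3ccccc3)c2)=C1 | intermediate
18 | O-diphenylphosphinite of 17 | c1ccccc1P(c1ccccc1)O[C@H](c2cc(OCc3ccccc3)c(OCc3ccccc3)c(OCc3ccccc3)c2)[C@H]1COC(c2ccc(OCc3ccccc3)c(OCc3ccccc3)c2)=C1 | intermediate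
19 | (2S,3S,4R)-2-[3,4-bis(benzyloxy)phenyl]-4-{(S)-hydroxy[3,4,5-tris(benzyloxy)phenyl]methyl}tetrahydrofuran-3-carbaldehyde | O[C@H](c2cc(OCc3ccccc3)c(OCc3ccccc3)c(OCc3ccccc3)c2)[C@H]1CO[C@H](c2ccc(OCc3ccccc3)c(OCc3ccccc3)c2)[C@H]1C=O | intermediate
20 | (1S,2R,4S,5R,8S)-8-[3,4-bis(benzyloxy)phenyl]-4-[3,4,5-tris(benzyloxy)phenyl]-3,7-dioxabicyclo[3.3.0]octan-2-ol | O[C@@H]1O[C@H](c3cc(OCc4ccccc4)c(OCc4ccccc4)c(OCc4ccccc4)c3)[C@H]2CO[C@H](c3ccc(OCc4ccccc4)c(OCc4ccccc4)c3)[C@@H]12 | intermediate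
21 | (1S,4S,5R,8S)-8-[3,4-bis(benzyloxy)phenyl]-4-[3,4,5-tris(benzyloxy)phenyl]-3,7-dioxabicyclo[3.3.0]octan-2-one | O=C1O[C@H](c3cc(OCc4ccccc4)c(OCc4ccccc4)c(OCc4ccccc4)c3)[C@H]2CO[C@H](c3ccc(OCc4ccccc4)c(OCc4ccccc4)c3)[C@@H]12 | intermediate
22 | (1S,4S,5R,8S)-8-(3,4-dihydroxyphenyl)-4-(3,4,5-trihydroxyphenyl)-3,7-dioxabicyclo[3.3.0]octan-2-one | O=C1O[C@H](c2cc(O)c(O)c(O)c2)[C@H]2CO[C@H](c3ccc(O)c(O)c3)[C@@H]12 | target

Total step count: 13. Longest linear sequence: 13 steps (from 1 and 2 to 22).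

**Steps most likely to fail**

**Step 11.**

What may go wrong:
- lack of turnover at the hindered trisubstituted enol ether;
- plain hydrogenation of the double bond;
- undirected addition from the open ring face;
- acid-triggered addition of the C4 hydroxyl to the enol ether.

The fallback sets out from 13 and comes back at 21, using known lactone chemistry.
- Ruthenium-vinylidene oxidative cyclisation of the homopropargylic alcohol 13 (CpRu(cod)Cl, tri(2-furyl)phosphine, N-hydroxysuccinimide, Bu4NBr, NaHCO3, DMF–H2O, 95 °C) would turn the two alkyne carbons into C1H2 and C2(=O). It gives (4R)-4-{(S)-(triisopropylsilyloxy)[3,4,5-tris(benzyloxy)phenyl]methyl}oxolan-2-one F1, in which the acyl group sits provisionally on the C6 oxygen.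
- The lithium enolate of F1 (LiHMDS, THF, −78 °C) should add to commercial 3,4-bis(benzyloxy)benzaldehyde anti to the bulky C5 branch (trans-selective lactone aldol). The product is (3S,4R)-3-{[3,4-bis(benzyloxy)phenyl](hydroxy)methyl}-4-{(S)-(triisopropylsilyloxy)[3,4,5-tris(benzyloxy)phenyl]methyl}oxolan-2-one F2. It has the correct C1, and the configuration of the C8 carbinol does not matter.
- TBAF would free the C4 hydroxyl to give (3S,4R)-3-{[3,4-bis(benzyloxy)phenyl](hydroxy)methyl}-4-{(S)-hydroxy[3,4,5-tris(benzyloxy)phenyl]methyl}oxolan-2-one F3.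
- Catalytic camphorsulfonic acid in CH2Cl2 should then shift the acyl group from the C6 oxygen to O3, giving (3S,4R,5S)-3-{[3,4-bis(benzyloxy)phenyl](hydroxy)methyl}-4-(hydroxymethyl)-5-[3,4,5-tris(benzyloxy)phenyl]oxolan-2-one F4.
- The same acid ionises the electron-rich C8 carbinol. The released C6 hydroxyl, now cis to the C8 branch, captures the benzylic cation with the aryl group turned exo (stereoconvergent SN1 etherification) to give 21.

**Step 5.**

What may go wrong:
- erosion of the anti preference with an aromatic aldehyde;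
- β-elimination of silyloxide from the organozinc;
- partial racemisation of the allenylmetal.

The fallback sets out from 8 and comes back at 12.
- Iridium-catalysed transfer-hydrogenative anti-(hydroxymethyl)allylation of 8 is the first operation. It uses the cyclic carbonate of cis-but-2-ene-1,4-diol and the catalyst formed from [Ir(cod)Cl]2, 4-cyano-3-nitrobenzoic acid and the SEGPHOS enantiomer that gives the (S)-carbinol, with i-PrOH as reductant. It would give (1S,2R)-2-ethenyl-1-[3,4,5-tris(benzyloxy)phenyl]propane-1,3-diol F5.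
- Selective primary silylation (TBSCl, imidazole) gives (1S,2R)-2-[(tert-butyldimethylsilyloxy)methyl]-1-[3,4,5-tris(benzyloxy)phenyl]but-3-en-1-ol F6.
- TIPSOTf/2,6-lutidine gives (3R,4S)-3-[(tert-butyldimethylsilyloxy)methyl]-4-(triisopropylsilyloxy)-4-[3,4,5-tris(benzyloxy)phenyl]but-1-ene F7.
- Ozonolysis with PPh3 work-up gives (2R,3S)-2-[(tert-butyldimethylsilyloxy)methyl]-3-(triisopropylsilyloxy)-3-[3,4,5-tris(benzyloxy)phenyl]propanal F8.
- Ohira–Bestmann homologation (K2CO3, MeOH) gives 12, which is acidified in the same flask as in step 7.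

**Step 9.**

What may go wrong: hydration or oligomerisation of the enol ether in the cationic gold medium, and loss during purification.

The fallback sets out from 15 and comes back at 16.
- The same alkynol is cyclised in methanol (Ph3PAuNTf2, catalytic p-TsOH, MeOH–CH2Cl2, rt), so that the enol ether is intercepted at once as a robust, chromatographable ketal. This is {(S)-[(3R)-5-[3,4-bis(benzyloxy)phenyl]-5-methoxyoxolan-3-yl][3,4,5-tris(benzyloxy)phenyl]methoxy}triisopropylsilane F9, formed by tandem cycloisomerisation and hydroalkoxylation as a mixture of ketal epimers.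
- Base-buffered loss of methanol (TMSOTf, i-Pr2NEt, CH2Cl2, −20 °C) can remove a proton only from C1, and it then unveils 16 under non-acidic conditions.

**Further compounds**

F1 | step 11 | (4R)-4-{(S)-(triisopropylsilyloxy)[3,4,5-tris(benzyloxy)phenyl]methyl}oxolan-2-one | CC(C)[Si](C(C)C)(C(C)C)O[C@H](c2cc(OCc3ccccc3)c(OCc3ccccc3)c(OCc3ccccc3)c2)[C@H]1COC(=O)C1
F2 | step 11 | (3S,4R)-3-{[3,4-bis(benzyloxy)phenyl](hydroxy)methyl}-4-{(S)-(triisopropylsilyloxy)[3,4,5-tris(benzyloxy)phenyl]methyl}oxolan-2-one | CC(C)[Si](C(C)C)(C(C)C)O[C@H](c2cc(OCc3ccccc3)c(OCc3ccccc3)c(OCc3ccccc3)c2)[C@H]1COC(=O)[C@@H]1C(O)c1ccc(OCc2ccccc2)c(OCc2ccccc2)c1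
F3 | step 11 | (3S,4R)-3-{[3,4-bis(benzyloxy)phenyl](hydroxy)methyl}-4-{(S)-hydroxy[3,4,5-tris(benzyloxy)phenyl]methyl}oxolan-2-one | O[C@H](c2cc(OCc3ccccc3)c(OCc3ccccc3)c(OCc3ccccc3)c2)[C@H]1COC(=O)[C@@H]1C(O)c1ccc(OCc2ccccc2)c(OCc2ccccc2)c1
F4 | step 11 | (3S,4R,5S)-3-{[3,4-bis(benzyloxy)phenyl](hydroxy)methyl}-4-(hydroxymethyl)-5-[3,4,5-tris(benzyloxy)phenyl]oxolan-2-one | O=C1O[C@H](c2cc(OCc3ccccc3)c(OCc3ccccc3)c(OCc3ccccc3)c2)[C@@H](CO)[C@H]1C(O)c1ccc(OCc2ccccc2)c(OCc2ccccc2)c1
F5 | step 5 | (1S,2R)-2-ethenyl-1-[3,4,5-tris(benzyloxy)phenyl]propane-1,3-diol | O[C@H](c1cc(OCc2ccccc2)c(OCc2ccccc2)c(OCc2ccccc2)c1)[C@@H](CO)C=C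
F6 | step 5 | (1S,2R)-2-[(tert-butyldimethylsilyloxy)methyl]-1-[3,4,5-tris(benzyloxy)phenyl]but-3-en-1-ol | O[C@H](c1cc(OCc2ccccc2)c(OCc2ccccc2)c(OCc2ccccc2)c1)[C@@H](CO[Si](C)(C)C(C)(C)C)C=C
F7 | step 5 | (3R,4S)-3-[(tert-butyldimethylsilyloxy)methyl]-4-(triisopropylsilyloxy)-4-[3,4,5-tris(benzyloxy)phenyl]but-1-ene | CC(C)[Si](C(C)C)(C(C)C)O[C@H](c1cc(OCc2ccccc2)c(OCc2ccccc2)c(OCc2ccccc2)c1)[C@@H](CO[Si](C)(C)C(C)(C)C)C=C
F8 | step 5 | (2R,3S)-2-[(tert-butyldimethylsilyloxy)methyl]-3-(triisopropylsilyloxy)-3-[3,4,5-tris(benzyloxy)phenyl]propanal | CC(C)[Si](C(C)C)(C(C)C)O[C@H](c1cc(OCc2ccccc2)c(OCc2ccccc2)c(OCc2ccccc2)c1)[C@@H](CO[Si](C)(C)C(C)(C)C)C=O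
F9 | step 9 | {(S)-[(3R)-5-[3,4-bis(benzyloxy)phenyl]-5-methoxyoxolan-3-yl][3,4,5-tris(benzyloxy)phenyl]methoxy}triisopropylsilane | CC(C)[Si](C(C)C)(C(C)C)O[C@H](c2cc(OCc3ccccc3)c(OCc3ccccc3)c(OCc3ccccc3)c2)[C@H]1COC(OC)(c2ccc(OCc3ccccc3)c(OCc3ccccc3)c2)C1
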